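## The problem

The target 13 consists of two identical 5,7-dihydroxy-2,2-dimethylchroman units, each with an isobutyryl group on C8, joined through their C6 atoms by one methine carbon that also carries a 5-methylhexyl chain. It has no stereocentre, because the bridging carbon bears two identical aryl groups, so every difficulty is regiochemical. Each benzene ring is fully substituted: oxygen on C5, C7 and C8a, and three different carbon substituents (bridge on C6, acyl on C8, pyran methylene on C4a). Only the C8a oxygen, between the acyl-bearing carbon and C4a, may become the pyran oxygen. The doubly benzylic methine between two electron-rich arenes can be lost by retro-Friedel–Crafts cleavage in strong acid or by quinone methide extrusion in hot alkali. The polyphenol anions are air-sensitive, and the tertiary alkyl aryl ether does not tolerate strong Lewis acids. The feature that opens the structure is that the six ring carbons and the isobutyryl carbonyl form a seven-carbon chain oxygenated on every second carbon (C7, C5, C8a and the acyl carbon). Each arene is therefore the Claisen cyclisation product of a 3,5,7-trioxo ester, whose stable cyclic form is a 4-hydroxy-6-(2-oxoalkyl)-2-pyrone. In that pyrone the future C6 is pyrone C3, the only nucleophilic ring carbon, so the bridge can be fixed without regiochemical choice before either arene exists.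

## Retrosynthesis

**13 to 11 (through 12).** The last skeletal bonds are the two O1–C2 bonds of the pyrans. Cutting them, with the C5 oxygens held as benzyl ethers in 12, leads to the bis(ortho-prenylphenol) 11. This cut is preferred to closing a pre-formed ether onto carbon, because the forward step is the acid-catalysed addition of a phenol to a trisubstituted alkene. With the other flanking oxygen benzylated, that addition can only go one way. The forward steps need an acid mild enough for the benzyl ethers and the methine bridge, then a neutral hydrogenolysis.

**11 to 9 and 10.** The two aryl–CH2 bonds (C4a–C4) are cut. Each arene of 9 has exactly one unsubstituted carbon, so the position of attack is not in question. The five-carbon unit comes from prenyl bromide 10. The forward reaction has to alkylate carbon and not oxygen.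

**9 to 8.** The benzyl groups on the oxygens para to the acyl groups are removed. This is the point where the three hydroxyls of each ring are told apart. The para hydroxyl is the most acidic and the only one not flanked by the ketone. Blocking it is what later forces the pyran to close onto the hydroxyl next to the acyl group. The forward reaction needs one etherification per ring, at oxygen.

**8 to 6 (through 7), the key disconnection.** In each arene the bond between the acyl-bearing carbon and the hydroxyl-bearing carbon next to the bridge is cut. This gives the bis(triketo ester) 7, whose stable form is the bis-pyrone 6.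
- Against cutting the aryl–bridge bonds: an acylphloroglucinol has two equivalent nucleophilic carbons and can oligomerise with an aldehyde, whereas the pyrone has one.
- Against cutting the aryl–acyl bonds: acylation of a bridged bis-phloroglucinol would have two free positions per ring to choose from.
- Simplification: both benzene rings vanish, and 6 is an isomer of 8 built from three simple pieces.
- Forward requirement: two lactone openings and two Claisen closures in one molecule without loss of the bridge.

**6 to 3 and 4 (through 5).** The two bonds from pyrone C3 to the bridging carbon are cut, giving two molecules of pyrone 3 and 6-methylheptanal 4. The forward reaction is the Knoevenagel–Michael dimerisation typical of 4-hydroxypyrones, passing through the alkylidene dione 5. It must take place at C3 and leave the side-chain methylene alone.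

**3 to 1 and 2.** The CH2–CO bond of the side chain is cut, giving 4-hydroxy-6-methyl-2-pyrone 1 and methyl isobutyrate 2. The forward reaction is the acylation of the pyrone dianion at its methyl carbon.

## Roads not taken

None of the three alternatives says where the bridged, fully substituted arenes come from. Each is a way of closing the pyrans on a bis-arene that still has to be made.

**Alternative 1:** The cut is at the two C8a–O1 bonds, with fluorine standing in for the pyran oxygen.
- Forward key step: the bis(fluoroarene) diol A2 (3-hydroxy-3-methylbutyl chains on the future C4a, all four phenols benzylated) is treated with KOtBu in DMF. Each tertiary alkoxide displaces the fluoride ortho to the isobutyryl group and gives the tetra-O-benzyl ether A1 of the target. Fourfold hydrogenolysis would finish.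
- Merits: the position of the pyran oxygen is fixed by a C–F bond, no hydroxyl has to be differentiated, and the closure runs in base, away from the acid-sensitive bridge. In regiochemical certainty this road is better than the chosen plan, which depends on a site-selective benzylation (step 4).
- Weak points: the fluorine-bearing carbon is activated by one ortho ketone only, and that ketone is twisted out of conjugation by two ortho substituents. The nucleophile is a hindered tertiary alkoxide. KOtBu can enolise the isopropyl ketone, which turns the activating group into a donor. A2 would also have to be built substituent by substituent on a preformed benzene, with no evident way to join two such rings through a secondary carbon.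
- Comparison: the chosen plan offsets its weaker regiochemical control by making both arenes and the bridge from four cheap building blocks in three steps, seven steps in all.

**Alternative 2:** The cut is at the four C2–CH3 bonds.
- Forward key step: in the bis(dihydrocoumarin) A4 the future pyran oxygen is the lactone oxygen. Excess MeMgBr adds twice to each lactone carbonyl and gives A3, with two tertiary alcohols and the former lactone oxygens as the only free phenols. Acid cyclodehydration and hydrogenolysis would follow.
- Merits: the pyran oxygen is marked as securely as in Alternative 1, and the geminal methyl groups come from the cheapest possible reagent. On regiochemistry it equals or beats the chosen plan.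
- Weak points: four Grignard additions must take place beside two aryl isopropyl ketones, which are protected only by steric shielding and by enolisation. A4 still needs the bridge, the acyl groups and differentiated oxygens on a preformed arene. Three operations remain after the key step.
- Comparison: the chosen plan is shorter, never exposes the ketones to a carbon nucleophile, and creates the arenes instead of decorating them.

**Alternative 3:** The cut is at the two C4a–C4 bonds, through a chromene.
- Forward key step: the bis(aryl 1,1-dimethylpropargyl ether) A6 carries the propargyl group on the oxygen next to the acyl group and a benzyl group on the para oxygen. On heating it undergoes a [3,3] shift to the free ortho carbon, a 1,5-hydrogen shift and an oxa-6π electrocyclisation, giving the bis(2H-chromene) A5. One hydrogenation would then saturate both chromene double bonds and remove the benzyl groups.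
- Merits: the carbon–carbon bond is formed intramolecularly and can only reach the free ortho carbon, so the C- versus O-alkylation question of step 5 does not arise. The end is a single operation. In these two respects it is better than the chosen endgame.
- Weak points: A6 requires etherification of a chelated hydroxyl beside the ketone with a tertiary propargylic electrophile while the second ortho hydroxyl stays free. It needs the same para-benzylation as the chosen plan and would in practice be made from 9. The cascade runs at high temperature on a bridged polyphenol.
- Comparison: in favour of the chosen plan are the direct use of prenyl bromide and the far simpler mono-alkylation at the one free ring carbon, with ring closure controlled by the same benzyl groups.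

Key step: step 3

Assumption: 6-methylheptanal 4 is taken as a purchasable aldehyde, like 1, 2 and 10. Pyrones are drawn as 4-hydroxy-2-pyrone tautomers, and 7 is drawn in its keto form although it exists in the flask as magnesium enolates.

## Route

Step 1
Reactants: 1 4-hydroxy-6-methyl-2H-pyran-2-one; 2 methyl 2-methylpropanoate (methyl isobutyrate)
Product: 3 4-hydroxy-6-(3-methyl-2-oxobutyl)-2H-pyran-2-one
Conditions: 1 (2.1 equiv), LiN(iPr)2 (4.3 equiv), THF, −78 °C; 2 (1.0 equiv), −78 → 0 °C; 1 M HCl
Reagents that add atoms: none
Why: Dianion C-acylation (Claisen-type condensation): the second equivalent of LiN(iPr)2 deprotonates the 6-methyl group of the lithium pyronolate, and the dienolate reacts with the ester at its terminal carbon, as is established for this pyrone with esters, aldehydes and alkyl halides. The product is deprotonated at once by the surplus dianion, which protects the new ketone from a second addition, and the single hindered α-hydrogen of 2 should keep proton transfer from the ester minor.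

Step 2
Reactants: 3 4-hydroxy-6-(3-methyl-2-oxobutyl)-2H-pyran-2-one (2.05 equiv); 4 6-methylheptanal
Product: 6 3,3'-(6-methylheptane-1,1-diyl)bis[4-hydroxy-6-(3-methyl-2-oxobutyl)-2H-pyran-2-one], via alkylidene pyrandione 5 (not isolated)
Conditions: piperidine (10 mol %), AcOH (10 mol %), EtOH, 25 → 50 °C
Reagents that add atoms: none
Why: Tandem Knoevenagel condensation and Michael addition, the reaction by which 4-hydroxycoumarins and 4-hydroxy-6-methyl-2-pyrone give 3,3'-alkylidene dimers with aldehydes. C3 of the acidic, fully enolised 4-hydroxypyrone is far more nucleophilic than the side-chain methylene, the alkylidene dione 5 should be captured by the second pyrone as fast as it forms, and the dimer is the thermodynamic sink.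

Step 3
Reactants: 6 3,3'-(6-methylheptane-1,1-diyl)bis[4-hydroxy-6-(3-methyl-2-oxobutyl)-2H-pyran-2-one]
Product: 8 1,1'-[(6-methylheptane-1,1-diyl)bis(2,4,6-trihydroxybenzene-3,1-diyl)]bis(2-methylpropan-1-one), via bis(triketo ester) 7 (not isolated)
Conditions: Mg(OMe)2 (10 equiv), MeOH, reflux, Ar; 1 M HCl
Reagents that add atoms: none
Why: Mg(OMe)2 converts both 4-hydroxypyrones into magnesium enolates, and methanolysis of each lactone (methoxide addition at C2, or trapping of the acylketene formed by E1cB ring opening) gives the chelated methyl 3,5,7-trioxo ester 7. In each half the C6 carbanion, flanked by the C5 and C7 carbonyls, adds to the C1 ester carbonyl; loss of methoxide and enolisation then give the arene, so the new bond joins the acyl-bearing carbon to the hydroxyl-bearing carbon next to the bridge. Both benzene rings close in the 6-(enolexo)-exo-trig mode, and no stereocentre is formed. The closest known reaction is the Mg(OMe)2-induced isomerisation of 4-hydroxy-6-(2-oxoalkyl)-2-pyrones to acylphloroglucinols, a biomimetic Claisen cyclisation; the present case adds a C3 substituent and runs twice in one molecule. Claisen closure has to win over aldol closure: C2 is fully substituted, so an aldol adduct of C2 with C7 cannot dehydrate to an arene and reverts, and C7 is a hindered isopropyl ketone. The bridge has to survive: with excess base both halves are enolates, so a retro-Michael fragmentation would have to expel a doubly charged leaving group. Magnesium chelation holds the chain folded, and the aromatic product is the thermodynamic sink.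

Step 4
Reactants: 8 1,1'-[(6-methylheptane-1,1-diyl)bis(2,4,6-trihydroxybenzene-3,1-diyl)]bis(2-methylpropan-1-one)
Product: 9 1,1'-{(6-methylheptane-1,1-diyl)bis[4-(benzyloxy)-2,6-dihydroxybenzene-3,1-diyl]}bis(2-methylpropan-1-one)
Conditions: BnBr (2.1 equiv), K2CO3 (2.2 equiv), DMF, 0 °C → rt, Ar
Reagents that add atoms: benzyl bromide, BrCc1ccccc1
Why: Williamson etherification under acidity control: the hydroxyl para to the acyl group is the most acidic and is not flanked by the ketone, so one equivalent of carbonate per ring should ionise it first, and in a dipolar aprotic solvent the phenoxide reacts at oxygen. Selective 4-O-alkylation of 2,4,6-trihydroxyacylbenzenes is established; here the 2-hydroxyl is further shielded by bridge and acyl group, and the 6-hydroxyl by chelation to the ketone.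

Step 5
Reactants: 9 1,1'-{(6-methylheptane-1,1-diyl)bis[4-(benzyloxy)-2,6-dihydroxybenzene-3,1-diyl]}bis(2-methylpropan-1-one); 10 1-bromo-3-methylbut-2-ene (prenyl bromide, 2.4 equiv)
Product: 11 1,1'-{(6-methylheptane-1,1-diyl)bis[4-(benzyloxy)-2,6-dihydroxy-5-(3-methylbut-2-en-1-yl)benzene-3,1-diyl]}bis(2-methylpropan-1-one)
Conditions: NaOMe (4.2 equiv), MeOH, 0 °C; 10, 0 °C → rt; 1 M HCl
Reagents that add atoms: none
Why: Phenoxide C-alkylation, the standard C-prenylation of acylphloroglucinols: in methanol the hydrogen-bonded phenoxide oxygens are poor nucleophiles, and the single free ring carbon of each arene, ortho to the 6-oxide and para to the 2-oxide, is the site of attack. Ipso attack at the bridge- or acyl-bearing carbons is sterically disfavoured.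

Step 6
Reactants: 11 1,1'-{(6-methylheptane-1,1-diyl)bis[4-(benzyloxy)-2,6-dihydroxy-5-(3-methylbut-2-en-1-yl)benzene-3,1-diyl]}bis(2-methylpropan-1-one)
Product: 12 1,1'-{(6-methylheptane-1,1-diyl)bis[5-(benzyloxy)-7-hydroxy-2,2-dimethyl-3,4-dihydro-2H-chromene-6,8-diyl]}bis(2-methylpropan-1-one)
Conditions: p-TsOH·H2O (20 mol %), toluene, 60 °C
Reagents that add atoms: none
Why: Acid-catalysed hydroalkoxylation of an ortho-prenylphenol: Markovnikov protonation gives the tertiary cation, which the neighbouring phenol captures in a 6-endo-trig closure. The other neighbour of the prenyl group is a benzyl ether, so only the hydroxyl next to the acyl group can close, which places the pyran oxygen para to the bridge; catalytic sulfonic acid should spare the benzyl ethers and the diarylmethine.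

Step 7
Reactants: 12 1,1'-{(6-methylheptane-1,1-diyl)bis[5-(benzyloxy)-7-hydroxy-2,2-dimethyl-3,4-dihydro-2H-chromene-6,8-diyl]}bis(2-methylpropan-1-one)
Product: 13 1,1'-[(6-methylheptane-1,1-diyl)bis(5,7-dihydroxy-2,2-dimethyl-3,4-dihydro-2H-chromene-6,8-diyl)]bis(2-methylpropan-1-one)
Conditions: H2 (1 atm), Pd/C (10 wt % Pd), EtOAc–MeOH, rt
Reagents that add atoms: none
Why: Hydrogenolysis of aryl benzyl ethers over Pd/C at atmospheric pressure under neutral conditions; the hindered, chelated aryl ketones, the chroman ethers and the diarylmethine C–H are not expected to react. The target has no stereocentre, so none has to be set.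

## Compound list

1 | 4-hydroxy-6-methyl-2H-pyran-2-one | CC1=CC(O)=CC(=O)O1 | starting material
2 | methyl 2-methylpropanoate (methyl isobutyrate) | COC(=O)C(C)C | starting material
3 | 4-hydroxy-6-(3-methyl-2-oxobutyl)-2H-pyran-2-one | CC(C)C(=O)CC1=CC(O)=CC(=O)O1 | intermediate
4 | 6-methylheptanal | CC(C)CCCCC=O | starting material
5 | 3-(6-methylheptylidene)-6-(3-methyl-2-oxobutyl)-2H-pyran-2,4(3H)-dione (not isolated, alkene geometry not defined) | CC(C)CCCCC=C1C(=O)C=C(CC(=O)C(C)C)OC1=O | intermediate
6 | 3,3'-(6-methylheptane-1,1-diyl)bis[4-hydroxy-6-(3-methyl-2-oxobutyl)-2H-pyran-2-one] | CC(C)CCCCC(C1=C(O)C=C(CC(=O)C(C)C)OC1=O)C1=C(O)C=C(CC(=O)C(C)C)OC1=O | intermediate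
7 | dimethyl 2,2'-(6-methylheptane-1,1-diyl)bis(8-methyl-3,5,7-trioxononanoate) (not isolated, magnesium enolates, epimerisable centres not defined) | CC(C)CCCCC(C(C(=O)OC)C(=O)CC(=O)CC(=O)C(C)C)C(C(=O)OC)C(=O)CC(=O)CC(=O)C(C)C | intermediate
8 | 1,1'-[(6-methylheptane-1,1-diyl)bis(2,4,6-trihydroxybenzene-3,1-diyl)]bis(2-methylpropan-1-one) | CC(C)CCCCC(c1c(O)cc(O)c(C(=O)C(C)C)c1O)c1c(O)cc(O)c(C(=O)C(C)C)c1O | intermediate
9 | 1,1'-{(6-methylheptane-1,1-diyl)bis[4-(benzyloxy)-2,6-dihydroxybenzene-3,1-diyl]}bis(2-methylpropan-1-one) | CC(C)CCCCC(c1c(OCc2ccccc2)cc(O)c(C(=O)C(C)C)c1O)c1c(OCc2ccccc2)cc(O)c(C(=O)C(C)C)c1O | intermediate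
10 | 1-bromo-3-methylbut-2-ene (prenyl bromide) | CC(C)=CCBr | starting material
11 | 1,1'-{(6-methylheptane-1,1-diyl)bis[4-(benzyloxy)-2,6-dihydroxy-5-(3-methylbut-2-en-1-yl)benzene-3,1-diyl]}bis(2-methylpropan-1-one) | CC(C)CCCCC(c1c(OCc2ccccc2)c(CC=C(C)C)c(O)c(C(=O)C(C)C)c1O)c1c(OCc2ccccc2)c(CC=C(C)C)c(O)c(C(=O)C(C)C)c1O | intermediate
12 | 1,1'-{(6-methylheptane-1,1-diyl)bis[5-(benzyloxy)-7-hydroxy-2,2-dimethyl-3,4-dihydro-2H-chromene-6,8-diyl]}bis(2-methylpropan-1-one) | CC(C)CCCCC(c1c(OCc2ccccc2)c2c(c(C(=O)C(C)C)c1O)OC(C)(C)CC2)c1c(OCc2ccccc2)c2c(c(C(=O)C(C)C)c1O)OC(C)(C)CC2 | intermediate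
13 | 1,1'-[(6-methylheptane-1,1-diyl)bis(5,7-dihydroxy-2,2-dimethyl-3,4-dihydro-2H-chromene-6,8-diyl)]bis(2-methylpropan-1-one) (CNP0275635.0, achiral) | CC(C)CCCCC(c1c(O)c2c(c(C(=O)C(C)C)c1O)OC(C)(C)CC2)c1c(O)c2c(c(C(=O)C(C)C)c1O)OC(C)(C)CC2 | target

## Step count and risks

Total: 7 steps. Longest linear sequence: 7 steps (1 → 3 → 6 → 8 → 9 → 11 → 12 → 13).

**Step 3 (key step).** Two processes are most likely to interfere.
- Lactone opening may be slow, because the 4-oxido-pyrone is a poor electrophile and C3 now carries a branched substituent. That would leave half-converted material.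
- The bridge may fragment: by retro-Michael cleavage of a mono-enolate of 6, or by quinone methide extrusion from the product on long heating in base, followed by tautomerisation of the alkylidene to an alkenyl arene.

Fallback: set out from 3 and apply the Mg(OMe)2 recyclisation to the monomer, which is the documented parent case, to give 1-(2,4,6-trihydroxyphenyl)-2-methylpropan-1-one F1. Then condense F1, in excess to hold back oligomers, with aldehyde 4 under mild acid catalysis. This forms the bridge between two arenes and rejoins the route at 8.

**Step 4.** Site selectivity may be poor, because the para hydroxyl now sits next to the bulky bridge and may be tied into inter-ring hydrogen bonds. Benzylation may then go to the hydroxyl between the free ring carbon and the acyl group, or to the free ring carbon itself.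

Fallback: set out from 3 and recyclise it to 1-(2,4,6-trihydroxyphenyl)-2-methylpropan-1-one F1, as in the fallback for step 3. Benzylate F1 at the para oxygen, where both ortho hydroxyls are equivalent and no bridge interferes, to give 1-[4-(benzyloxy)-2,6-dihydroxyphenyl]-2-methylpropan-1-one F2. Condense two molecules of F2 with aldehyde 4; its two free ring carbons are equivalent, so the bridged product is 9, where the route is rejoined.

**Step 5.** O-prenylation of the chelated hydroxyls, dearomatising ipso alkylation and incomplete twofold alkylation may compete with attack at the free ring carbon.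

Fallback: set out from 9 and carry out an acid-mediated Friedel–Crafts chroman annulation with 2-methylbut-3-en-2-ol and BF3·OEt2 in dioxane. The allyl cation attacks the only free ring carbon and the adjacent free hydroxyl closes the ring in the same flask. The route is rejoined at 12 and no new compound is made.

**Step 2.** Condensation of the aldehyde at the side-chain methylene of 3, or self-condensation of the aldehyde under amine catalysis, may divert material from the C3 dimer.

Fallback: reverse the order. Set out from 1 and 4 and form the bridge first, on the pyrone that has no second acidic methylene, to give 3,3'-(6-methylheptane-1,1-diyl)bis(4-hydroxy-6-methyl-2H-pyran-2-one) F3. Then deprotonate F3 fourfold with LiN(iPr)2 and acylate both methyl groups with 2, returning to the route at 6.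

## Further compounds

F1 | step 3 | 1-(2,4,6-trihydroxyphenyl)-2-methylpropan-1-one | CC(C)C(=O)c1c(O)cc(O)cc1O
F2 | step 4 | 1-[4-(benzyloxy)-2,6-dihydroxyphenyl]-2-methylpropan-1-one | CC(C)C(=O)c1c(O)cc(OCc2ccccc2)cc1O
F0 | step 5 | none | none
F3 | step 2 | 3,3'-(6-methylheptane-1,1-diyl)bis(4-hydroxy-6-methyl-2H-pyran-2-one) | CC(C)CCCCC(C1=C(O)C=C(C)OC1=O)C1=C(O)C=C(C)OC1=O
A1 | alternative 1 | 1,1'-{(6-methylheptane-1,1-diyl)bis[5,7-bis(benzyloxy)-2,2-dimethyl-3,4-dihydro-2H-chromene-6,8-diyl]}bis(2-methylpropan-1-one) | CC(C)CCCCC(c1c(OCc2ccccc2)c2c(c(C(=O)C(C)C)c1OCc1ccccc1)OC(C)(C)CC2)c1c(OCc2ccccc2)c2c(c(C(=O)C(C)C)c1OCc1ccccc1)OC(C)(C)CC2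
A2 | alternative 1 | 1,1'-{(6-methylheptane-1,1-diyl)bis[2,4-bis(benzyloxy)-6-fluoro-5-(3-hydroxy-3-methylbutyl)benzene-3,1-diyl]}bis(2-methylpropan-1-one) | CC(C)CCCCC(c1c(OCc2ccccc2)c(CCC(C)(C)O)c(F)c(C(=O)C(C)C)c1OCc1ccccc1)c1c(OCc2ccccc2)c(CCC(C)(C)O)c(F)c(C(=O)C(C)C)c1OCc1ccccc1
A3 | alternative 2 | 1,1'-{(6-methylheptane-1,1-diyl)bis[2,4-bis(benzyloxy)-6-hydroxy-5-(3-hydroxy-3-methylbutyl)benzene-3,1-diyl]}bis(2-methylpropan-1-one) | CC(C)CCCCC(c1c(OCc2ccccc2)c(CCC(C)(C)O)c(O)c(C(=O)C(C)C)c1OCc1ccccc1)c1c(OCc2ccccc2)c(CCC(C)(C)O)c(O)c(C(=O)C(C)C)c1OCc1ccccc1
A4 | alternative 2 | 6,6'-(6-methylheptane-1,1-diyl)bis[5,7-bis(benzyloxy)-8-(2-methylpropanoyl)-3,4-dihydro-2H-chromen-2-one] | CC(C)CCCCC(c1c(OCc2ccccc2)c2c(c(C(=O)C(C)C)c1OCc1ccccc1)OC(=O)CC2)c1c(OCc2ccccc2)c2c(c(C(=O)C(C)C)c1OCc1ccccc1)OC(=O)CC2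
A5 | alternative 3 | 1,1'-{(6-methylheptane-1,1-diyl)bis[5-(benzyloxy)-7-hydroxy-2,2-dimethyl-2H-chromene-6,8-diyl]}bis(2-methylpropan-1-one) | CC(C)CCCCC(c1c(OCc2ccccc2)c2c(c(C(=O)C(C)C)c1O)OC(C)(C)C=C2)c1c(OCc2ccccc2)c2c(c(C(=O)C(C)C)c1O)OC(C)(C)C=C2
A6 | alternative 3 | 1,1'-{(6-methylheptane-1,1-diyl)bis[4-(benzyloxy)-2-hydroxy-6-(2-methylbut-3-yn-2-yloxy)benzene-3,1-diyl]}bis(2-methylpropan-1-one) | CC(C)CCCCC(c1c(OCc2ccccc2)cc(OC(C)(C)C#C)c(C(=O)C(C)C)c1O)c1c(OCc2ccccc2)cc(OC(C)(C)C#C)c(C(=O)C(C)C)c1O
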